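**Strategy.** Ring C is disconnected at C2–C3 and O1–C8a, so that C2 and O1 arrive together as an aldehyde carbonyl. The route exploits the β-aryloxy ketone O1–C2–C3–C4(=O) of ring C, an aldol retron, and the position of C8a of ring A ortho to the C4 acyl group, where a C8a–F bond is a vinylogous acyl fluoride. In one flask a catalytic asymmetric Mukaiyama aldol addition joins C3 to C2 and sets (2S); fluoride then unmasks the aldol oxygen, which displaces fluoride at C8a. The precursors are the enol silane of a fully substituted 6-fluoro-3-geranylacetophenone, assembled regiospecifically from 5-fluororesorcinol, and 4-(methoxymethoxy)benzaldehyde.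

Key step: step 6

Assumption: aldehyde 13 is bought, and the (R)-tryptophan-derived catalyst is taken to expose the Si face of 13 (mirror image of the accepted model for its antipode); the antipodal catalyst would be used if the first run showed the opposite sense.

Geranyl = (2E)-3,7-dimethylocta-2,6-dien-1-yl; MOM = methoxymethyl.

**Step 1**
Reactants: 1 5-fluororesorcinol
Product: 2 5-fluoro-2-iodobenzene-1,3-diol
Conditions: I2, NaHCO3, H2O–THF, 0 °C → rt
Reagents that add atoms: iodine, II
Why: Electrophilic aromatic iodination under the bicarbonate conditions that iodinate resorcinol itself between the hydroxyls should place iodine at C2, which is ortho to both hydroxyls and para to fluorine, while C4 and C6 are inductively deactivated by the adjacent fluorine.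

**Step 2**
Reactants: 2 5-fluoro-2-iodobenzene-1,3-diol
Product: 3 5-fluoro-2-iodo-1,3-bis(methoxymethoxy)benzene
Conditions: NaH, MOMCl, DMF, 0 °C → rt
Reagents that add atoms: chloromethyl methyl ether, COCCl
Why: Williamson etherification of both phenoxides gives acetal ethers that survive the organolithium steps, the Lewis acid and fluoride, and are removed together at the end.

**Step 3**
Reactants: 3 5-fluoro-2-iodo-1,3-bis(methoxymethoxy)benzene; 4 geranyl bromide
Product: 7 5-fluoro-2-geranyl-1,3-bis(methoxymethoxy)benzene, via aryllithium 5 (not isolated), via arylcopper 6 (not isolated)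
Conditions: n-BuLi, THF, −78 °C; CuBr·SMe2 (1 equiv), −78 → −40 °C; then 4, −78 → 0 °C
Reagents that add atoms: none
Why: Iodine–lithium exchange fixes the metal at the carbon between the two MOM ethers whatever the acidifying effect of fluorine, and the arylcopper formed by transmetalation should couple with geranyl bromide by α-selective SN2 allylic substitution with retention of the E-alkene.

**Step 4**
Reactants: 7 5-fluoro-2-geranyl-1,3-bis(methoxymethoxy)benzene
Product: 10 1-[6-fluoro-3-geranyl-2,4-bis(methoxymethoxy)phenyl]ethan-1-one, via aryllithium 8 (not isolated), via tetrahedral adduct 9 (not isolated)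
Conditions: s-BuLi, THF, −78 °C; MeC(O)N(OMe)Me, −78 °C; AcOH quench
Reagents that add atoms: N-methoxy-N-methylacetamide, CC(=O)N(C)OC
Why: Directed ortho-metalation removes one of the two equivalent ring hydrogens, each flanked by fluorine and a MOM ether, and the aryllithium is acylated by the Weinreb amide through a chelated tetrahedral adduct that releases the methyl ketone only on quench (Weinreb ketone synthesis), the low temperature keeping the ortho-fluoroaryllithium from losing LiF.

**Step 5**
Reactants: 10 1-[6-fluoro-3-geranyl-2,4-bis(methoxymethoxy)phenyl]ethan-1-one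
Product: 12 trimethyl({1-[6-fluoro-3-geranyl-2,4-bis(methoxymethoxy)phenyl]ethenyl}oxy)silane, via lithium enolate 11 (not isolated)
Conditions: LiN(SiMe3)2, THF, −78 °C; Me3SiCl, −78 → 0 °C; pentane, filtration
Reagents that add atoms: chlorotrimethylsilane, C[Si](C)(C)Cl
Why: Kinetic deprotonation of the only enolizable position (the methyl group) and O-silylation of the lithium enolate give the enol silane needed for the Mukaiyama aldol addition.

**Step 6**
Reactants: 12 trimethyl({1-[6-fluoro-3-geranyl-2,4-bis(methoxymethoxy)phenyl]ethenyl}oxy)silane; 13 4-(methoxymethoxy)benzaldehyde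
Product: 16 (2S)-6-geranyl-5,7-bis(methoxymethoxy)-2-[4-(methoxymethoxy)phenyl]-2,3-dihydro-4H-chromen-4-one, via silyl aldol 14 (not isolated), via caesium aldolate 15 (not isolated)
Conditions: 13 (1.2 equiv), (R)-tryptophan-derived N-tosyl B-butyl-1,3,2-oxazaborolidin-5-one (20 mol %), EtCN, −78 °C; then CsF, 18-crown-6, DMF, −40 → 0 °C, same flask
Reagents that add atoms: none
Why: The chiral boron Lewis acid binds aldehyde 13 and enol silane 12 adds to its Si face through an open Mukaiyama aldol transition state, forming C2–C3 and, after silyl transfer, silyl ether 14; fluoride then removes silicon and alkoxide 15 adds to C8a and expels fluoride (SNAr through a Meisenheimer complex stabilised by the ortho C4 ketone), forming O1–C8a, the expelled fluoride carrying on the desilylation. The closest known reaction types are the oxazaborolidinone-catalysed Mukaiyama aldol addition of aryl methyl ketone enol silanes and the fluoride-mediated etherification of silyl ethers with activated aryl fluorides, which together amount to a stepwise hetero-Diels–Alder reaction of the aldehyde across the unit C3=C4(OSi)–C4a=C8a(F). Ring C closes by a 6-endo-trig addition–elimination at C8a, the C8a=C4a bond of the vinylogous acyl fluoride lying inside the new ring. The only new stereocenter, C2, is set in the aldol event under catalyst control and is not touched by the ring closure, because the C2–O bond is never broken. The step needs face selectivity, supplied by the catalyst; site selectivity, secured because C8a carries the only fluorine while the other ortho carbon C5 carries the far poorer leaving group OMOM and the C5 and C7 oxygens are meta to C8a and do not deactivate it; and ring closure faster than retro-aldol cleavage of 15, which is why 13 is used in slight excess so that no enol silane survives into the fluoride stage and the closure is run cold.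

**Step 7**
Reactants: 16 (2S)-6-geranyl-5,7-bis(methoxymethoxy)-2-[4-(methoxymethoxy)phenyl]-2,3-dihydro-4H-chromen-4-one
Product: 17 bonannione A
Conditions: 3 M aq HCl, MeOH, 40 °C, short reaction time
Reagents that add atoms: none
Why: Acid-catalysed acetal exchange with methanol (MOM cleavage) releases the three phenols as dimethoxymethane, and the mild temperature is chosen so that the trisubstituted alkenes of the geranyl chain are not protonated and the C2 centre, which is not involved, keeps its configuration.

**Compound list**

1 | 5-fluororesorcinol (5-fluorobenzene-1,3-diol) | Oc1cc(O)cc(F)c1 | starting material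
2 | 5-fluoro-2-iodobenzene-1,3-diol | Oc1cc(F)cc(O)c1I | intermediate
3 | 5-fluoro-2-iodo-1,3-bis(methoxymethoxy)benzene | COCOc1cc(F)cc(OCOC)c1I | intermediate
4 | geranyl bromide, (2E)-1-bromo-3,7-dimethylocta-2,6-diene | CC(C)=CCC/C(C)=C/CBr | starting material
5 | [4-fluoro-2,6-bis(methoxymethoxy)phenyl]lithium | [Li]c1c(OCOC)cc(F)cc1OCOC | intermediate
6 | [4-fluoro-2,6-bis(methoxymethoxy)phenyl]copper | [Cu]c1c(OCOC)cc(F)cc1OCOC | intermediate
7 | 5-fluoro-2-geranyl-1,3-bis(methoxymethoxy)benzene | CC(C)=CCC/C(C)=C/Cc1c(OCOC)cc(F)cc1OCOC | intermediate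
8 | [6-fluoro-3-geranyl-2,4-bis(methoxymethoxy)phenyl]lithium | CC(C)=CCC/C(C)=C/Cc1c(OCOC)cc(F)c([Li])c1OCOC | intermediate
9 | lithium 1-[6-fluoro-3-geranyl-2,4-bis(methoxymethoxy)phenyl]-1-[methoxy(methyl)amino]ethan-1-olate | CC(C)=CCC/C(C)=C/Cc1c(OCOC)cc(F)c(C(C)(O[Li])N(C)OC)c1OCOC | intermediate
10 | 1-[6-fluoro-3-geranyl-2,4-bis(methoxymethoxy)phenyl]ethan-1-one | CC(C)=CCC/C(C)=C/Cc1c(OCOC)cc(F)c(C(C)=O)c1OCOC | intermediate
11 | lithium enolate of 10 | CC(C)=CCC/C(C)=C/Cc1c(OCOC)cc(F)c(C(=C)O[Li])c1OCOC | intermediate
12 | trimethyl({1-[6-fluoro-3-geranyl-2,4-bis(methoxymethoxy)phenyl]ethenyl}oxy)silane | CC(C)=CCC/C(C)=C/Cc1c(OCOC)cc(F)c(C(=C)O[Si](C)(C)C)c1OCOC | intermediate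
13 | 4-(methoxymethoxy)benzaldehyde | COCOc1ccc(C=O)cc1 | starting material
14 | (3S)-1-[6-fluoro-3-geranyl-2,4-bis(methoxymethoxy)phenyl]-3-[4-(methoxymethoxy)phenyl]-3-[(trimethylsilyl)oxy]propan-1-one | CC(C)=CCC/C(C)=C/Cc1c(OCOC)cc(F)c(C(=O)C[C@@H](c2ccc(OCOC)cc2)O[Si](C)(C)C)c1OCOC | intermediate
15 | caesium (1S)-3-[6-fluoro-3-geranyl-2,4-bis(methoxymethoxy)phenyl]-1-[4-(methoxymethoxy)phenyl]-3-oxopropan-1-olate | CC(C)=CCC/C(C)=C/Cc1c(OCOC)cc(F)c(C(=O)C[C@@H](c2ccc(OCOC)cc2)O[Cs])c1OCOC | intermediate
16 | (2S)-6-geranyl-5,7-bis(methoxymethoxy)-2-[4-(methoxymethoxy)phenyl]-2,3-dihydro-4H-chromen-4-one | CC(C)=CCC/C(C)=C/Cc1c(OCOC)cc2c(c1OCOC)C(=O)C[C@@H](c1ccc(OCOC)cc1)O2 | intermediate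
17 | bonannione A, (2S)-6-geranyl-5,7-dihydroxy-2-(4-hydroxyphenyl)-2,3-dihydro-4H-chromen-4-one | CC(C)=CCC/C(C)=C/Cc1c(O)cc2c(c1O)C(=O)C[C@@H](c1ccc(O)cc1)O2 | target

**Step count and risks**

Total step count: 7. Longest linear sequence: 7 steps (1 → 17); 4 and 13 enter as bought fragments.

Steps most likely to fail:

Step 6. The free alkoxide may undergo retro-aldol cleavage and recombination before ring closure, which would erode the enantiomeric purity; facial control with the hindered enol silane may also be incomplete. The fallback sets out from ketone 10 and separates bond formation from stereocontrol. Methyl 4-hydroxybenzoate is protected (NaH, MOMCl) to give methyl 4-(methoxymethoxy)benzoate F1. Claisen condensation of the lithium enolate of 10 with F1 (LiN(SiMe3)2, THF) should give 1-[6-fluoro-3-geranyl-2,4-bis(methoxymethoxy)phenyl]-3-[4-(methoxymethoxy)phenyl]propane-1,3-dione F2. On warming in DMF its enolate oxygen should displace fluoride at C8a (intramolecular SNAr) to give the flavone 6-geranyl-5,7-bis(methoxymethoxy)-2-[4-(methoxymethoxy)phenyl]-4H-chromen-4-one F3. Enantioselective conjugate reduction with a CuH catalyst generated from Cu(OAc)2, the appropriate enantiomer of DTBM-SEGPHOS, (EtO)2MeSiH and t-BuOH should reduce only the C2=C3 enone bond, leave the geranyl alkenes untouched and set C2 by ligand-controlled hydride delivery. This comes back to the route at 16.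

Step 1. Iodination may lack site selectivity (attack at C4 next to fluorine) or run on to di-iodide. The fallback sets out from 1 and uses blocking groups instead. Protection (NaH, MOMCl) gives 1-fluoro-3,5-bis(methoxymethoxy)benzene F4. Two rounds of ortho-lithiation and silylation (s-BuLi, THF, −78 °C; Me3SiCl) at the two fluorine-flanked positions give [2-fluoro-4,6-bis(methoxymethoxy)-1,3-phenylene]bis(trimethylsilane) F5. Lithiation at the only remaining ring position, between the MOM ethers (n-BuLi, THF, 0 °C), then CuBr·SMe2 and 4, gives [2-fluoro-5-geranyl-4,6-bis(methoxymethoxy)-1,3-phenylene]bis(trimethylsilane) F6. Protodesilylation with Bu4NF in wet DMF comes back to the route at 7.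

Step 7. Acid may protonate the geranyl alkenes, leading to cyclisation onto the flanking C5 or C7 phenol or to addition of methanol. The fallback sets out from 16 and avoids protic acid. Me3SiOTf and 2,2'-bipyridyl (CH2Cl2, 0 °C) should exchange the three aryl MOM ethers for silyl ethers, giving the tris(trimethylsilyl) ether of bonannione A F7. Neutral hydrolysis (H2O–THF) of the silyl ethers comes back to the route at 17.

**Further compounds**

F1 | step 6 | methyl 4-(methoxymethoxy)benzoate | COCOc1ccc(C(=O)OC)cc1
F2 | step 6 | 1-[6-fluoro-3-geranyl-2,4-bis(methoxymethoxy)phenyl]-3-[4-(methoxymethoxy)phenyl]propane-1,3-dione | CC(C)=CCC/C(C)=C/Cc1c(OCOC)cc(F)c(C(=O)CC(=O)c2ccc(OCOC)cc2)c1OCOC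
F3 | step 6 | 6-geranyl-5,7-bis(methoxymethoxy)-2-[4-(methoxymethoxy)phenyl]-4H-chromen-4-one | CC(C)=CCC/C(C)=C/Cc1c(OCOC)cc2oc(-c3ccc(OCOC)cc3)cc(=O)c2c1OCOC
F4 | step 1 | 1-fluoro-3,5-bis(methoxymethoxy)benzene | COCOc1cc(F)cc(OCOC)c1
F5 | step 1 | [2-fluoro-4,6-bis(methoxymethoxy)-1,3-phenylene]bis(trimethylsilane) | COCOc1cc(OCOC)c([Si](C)(C)C)c(F)c1[Si](C)(C)C
F6 | step 1 | [2-fluoro-5-geranyl-4,6-bis(methoxymethoxy)-1,3-phenylene]bis(trimethylsilane) | CC(C)=CCC/C(C)=C/Cc1c(OCOC)c([Si](C)(C)C)c(F)c([Si](C)(C)C)c1OCOC
F7 | step 7 | tris(trimethylsilyl) ether of bonannione A | CC(C)=CCC/C(C)=C/Cc1c(O[Si](C)(C)C)cc2c(c1O[Si](C)(C)C)C(=O)C[C@@H](c1ccc(O[Si](C)(C)C)cc1)O2
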